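Readings and results come from a simulation from invented constants; the scatter is artificial.

Don't compare flasks by the clock. North-west and south both stop at 2.5 min, but a minute at 115 °C is not a minute at 100 °C. Count substrate half-lives instead.

| flask | substrate | partner | free catalyst | temperature | remark | time |
|---|---|---|---|---|---|---|
| dusk | 0.80 M | 0.60 equiv | 2.4 mol% | 95 °C | run made earlier |  |
| autumn | 0.80 M | 2.4 equiv | 2.4 mol% | 108 °C | run made earlier |  |
| north-west | 0.80 M | 1.20 equiv | 2.4 mol% | 100 °C |  | 2.5 min |
| south | 0.80 M | 1.20 equiv | 2.4 mol% | 115 °C |  | 2.5 min |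

| run | time / s | isomer of the product / % | target / % | catalyst intermediate D / % | substrate / % |
|---|---|---|---|---|---|
| dusk | 10.0 | 0 | 2 | 2 | 101 |
| dusk | 12.0 | 5 | 2 | 0 | 96 |
| dusk | 20.0 | 2 | 7 | 0 | 96 |
| dusk | 30.0 | 0 | 7 | 0 | 90 |
| dusk | 50.0 | 0 | 16 | 1 | 84 |
| dusk | 90.0 | 1 | 27 | 0 | 68 |
| autumn | 10.0 | 2 | 10 | 3 | 86 |
| autumn | 20.0 | 3 | 20 | 0 | 81 |
| autumn | 30.0 | 6 | 26 | 0 | 73 |
| autumn | 50.0 | 6 | 37 | 0 | 57 |
| autumn | 60.0 | 5 | 40 | 0 | 53 |
| autumn | 90.0 | 16 | 55 | 0 | 35 |

(standard deviation of a reading: 2 percentage points)

- which of these there is most of at the end, counted by the substrate in it, north-west (catalyst intermediate D / isomer of the product / substrate / target)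
- which of these there is most of at the end, counted by the substrate in it, south (catalyst intermediate D / isomer of the product / substrate / target)
- the largest of these amounts at the end, in percent of the substrate charged, north-west
- the largest of these amounts at the end, in percent of the substrate charged, south

- in percentages every species weighs as the substrate in it: one spent catalyst counts as two
- candidate steps: catalyst intermediate D -> free catalyst + target; target <-> isomer of the product; catalyst intermediate B -> catalyst intermediate C; partner + free catalyst -> catalyst intermediate A; catalyst intermediate A -> released group + catalyst intermediate B; substrate + catalyst intermediate C <-> catalyst intermediate D; 2 catalyst intermediate D -> spent catalyst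

1. Top rung: the catalyst forms. Catalyst intermediate D reads 3% in the autumn run at 10.0 s and 0% at 20.0 s, near the scatter of 2 percentage points. So book the charged substrate as substrate, target or isomer of the product.

2. Middle rung: the substrate. Treat its loss as first-order in substrate, with rate constant k. The last readings give k = 0.00429 s⁻¹ in the dusk run and 0.0117 s⁻¹ in the autumn run. Partner differs there too, but book the whole ratio to temperature, evenly in ln k per degree. This gives 0.00630 s⁻¹ for north-west and 0.0200 s⁻¹ for south.

3. Count. North-west stands at 1.36: this is n, the elapsed time divided by the substrate half-life. South stands at 4.33. The last readings stand at 0.556 in dusk and 1.51 in autumn.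

4. Bottom rung: the isomer. Let g be the isomer's share of converted material per unit of n. The last readings give 0.0642 in dusk and 0.149 in autumn. Both are loose at a scatter of 2 points, so take the mean, 0.106.

5. Commit. For north-west, my count puts substrate left at 38.9%, less than target at 52.3%. For south, my count puts substrate left at 4.98% and the isomer share at 0.459, less than 0.5. So target leads at 51.2%. But south's count is more than autumn's, so this step goes past the readings.

6. The forecast gives target at 51% in north-west and target at 54% in south, adding for south: “Target still leads, though less certainly”.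

7. The flasks give target at 52.8% in north-west and target at 51.0% in south.

    catalyst intermediate D → free catalyst + target (k = 1.50 s⁻¹, Ea = 92.0 kJ mol⁻¹)
    target ⇌ isomer of the product (K = 1.30, k = 0.00250 s⁻¹, Ea = 95.0 kJ mol⁻¹, ΔH = 33.0 kJ mol⁻¹)
    catalyst intermediate B → catalyst intermediate C (k = 130 s⁻¹, Ea = 75.0 kJ mol⁻¹)
    partner + free catalyst → catalyst intermediate A (k = 1.30 M⁻¹ s⁻¹, Ea = 53.0 kJ mol⁻¹)
    catalyst intermediate A → released group + catalyst intermediate B (k = 1.70 s⁻¹, Ea = 84.0 kJ mol⁻¹)
    substrate + catalyst intermediate C ⇌ catalyst intermediate D (K = 3.00 M⁻¹, k = 0.770 M⁻¹ s⁻¹, Ea = 54.0 kJ mol⁻¹, ΔH = −68.0 kJ mol⁻¹)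
    2 catalyst intermediate D → spent catalyst (k = 0.530 M⁻¹ s⁻¹, Ea = 72.0 kJ mol⁻¹)
    (constants at 100 °C)

South holds 39.2% isomer of the product and 9.69% substrate. Use the count again on north-west at 1.25 min: n is 0.680, so the count gives 62.4% substrate, and north-west holds 62.1%. Now take the south flask read at 1.0 min: n is 1.73, so the count gives 30.1% substrate, and that flask holds 43.8%.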